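(The constants used here are made up; no experiment stands behind them.)

K2 times the charged cZ is 2.9, the ratio of J.Z to J at the balance of step two taken by itself with cZ at its charge; dusk and summer carry the same charge and differ in time.

- dusk: J 0.50 M; Z 0.750 M; time 6.0 h
- summer: J 0.50 M; Z 0.750 M; time 15 h

    J → D (k1 = 0.0012 /min)
    J + Z ⇌ J.Z (K2 = 3.8 /M, k2 = 3.7 × 10⁻⁴ /M/min)
    J.Z ⇌ Q (K3 = 0.51, k3 = 0.0010 /min)

1. which of these there is most of at the end, counted by the J in it, dusk (Q / J.Z / J / D)
2. which of these there is most of at the end, counted by the J in it, summer (Q / J.Z / J / D)
3. how much there is at the end of the one of these that leads, in percent of the J charged: dusk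
4. how much there is at the end of the one of these that leads, in percent of the J charged: summer

Here is what looks wrong: binding favours J.Z by that ratio, yet at the start of summer step one uses J 4.3 times as fast as the forward direction of step two does. The two numbers answer different questions: one is a balance of step two taken by itself, the other compares speeds. So I count turnovers. At dusk step two gets 0.0999 forward turnovers, fewer than the 0.432 of step one and under 1, so I expect J.Z to stay short of that ratio.

I hold cZ at its charge, which makes the loss of J pseudo-first-order, and I drop the way back from J.Z, whose constant 9.74 × 10⁻⁵ /min is smaller than that of step one. Then: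

N, dusk = (0.0012 /min + 3.7 × 10⁻⁴ /M/min × 0.750 M) × 6.0 h = 0.532

N, summer, the same over 15 h = 1.33

share to D, s = 0.0012 /min / (0.0012 /min + 3.7 × 10⁻⁴ /M/min × 0.750 M) = 81.2%

J = exp(−N), D = s × (1 − exp(−N))

N is the turnover count, the summed first-order constants of J's loss times the time. At dusk I get J in the lead at 58.7%. In summer I get D at 59.7%.

The forecast, with “Treat Z as nearly constant”, names J at 59% for dusk and D at 60.2% for summer, both figures a little above mine.

The flask gives J at 59.0% at dusk and D at 60.1% in summer.

In summer, step two has 18% of its turnover up to the end behind it after 1.50 h while step three has 3.0%, and step one reaches half of its turnover up to the end by 5.21 h. Summer ends with 91.5% of the Z free, and its J reads as 1.30 turnovers against the 1.33 counted. In the neighbour of summer charged with 0.19 M of Z, N comes to 1.14, so exp(−N) is 32.0%, and that flask holds J at 32% and D at 64.5%.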